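(The data were computed with made-up constants; scatter was added.)

Product stands at 25% of the charge in the beta run and at 78% in the eta run after 30.0 min, so the share of the charge that ends as product rises with the charge.

| flask | substrate | remark | time |
|---|---|---|---|
| beta | 0.026 M | run made earlier |  |
| alpha | 0.093 M | run made earlier |  |
| eta | 0.42 M | run made earlier |  |
| larch | 0.060 M |  | 1.0 h |
| ash | 0.30 M |  | 1.0 h |
| cedar | 0.025 M |  | 1.0 h |
| alder | 0.40 M |  | 1.0 h |
| elm | 0.10 M |  | 1.0 h |
| maple | 0.050 M |  | 1.0 h |

| run | time / min | product / % | substrate / % |
|---|---|---|---|
| beta | 5.00 | 12 | 66 |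
| beta | 10.0 | 18 | 46 |
| beta | 15.0 | 21 | 32 |
| beta | 30.0 | 25 | 12 |
| beta | 60.0 | 24 | 5 |
| alpha | 12.0 | 44 | 24 |
| alpha | 25.0 | 47 | 7 |
| alpha | 40.0 | 50 | 4 |
| alpha | 50.0 | 50 | 4 |
| alpha | 60.0 | 53 | 3 |
| eta | 5.00 | 67 | 20 |
| eta | 10.0 | 71 | 11 |
| eta | 15.0 | 77 | 6 |
| eta | 30.0 | 78 | 2 |
| eta | 60.0 | 77 | 4 |

(readings scatter by 1.5 percentage points)

- a species is counted by the substrate in it: one product counts as two
- a reading or a percentage of product counts all its forms, free or not

1. ranking by amount of product, in percent of the substrate charged, from high to low, at 1.0 h (larch / ash / cedar / alder / elm / maple)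
2. the same order at 4.0 h (larch / ash / cedar / alder / elm / maple)
3. the amount of product, in percent of the substrate charged of the flask you put first, at 1.0 h
4. the amount of product, in percent of the substrate charged of the flask you put last, at 1.0 h

The main step alone, two substrate pairing to one product, gives the charge no other place to go. The beta run refutes this: at 60.0 min it reads 24% product and 5% substrate, so 71.0% of its charge has gone elsewhere.

Substrate in the beta run falls between 15.0 min and 30.0 min at about 0.0654 /min, which suggests a second, first-order loss. With y the fraction of the charge still present, pairing takes a·y·y while the loss takes y. Here a = g × charge is the competition number, a selectivity factor, and g is the competition constant: the start ratio of the two uses of substrate per unit of charge. Integrating y from the full charge to nothing gives the final share: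

Y = 1 − ln(1 + a)/a

Turned round, this can be iterated on a plateau:

a → ln(1 + a)/(1 − Y)

The eta plateau is 77.3%. Starting from a = 10, one round gives 10.6, and putting that back in gives 10.8. So g is 25.7 /M. The beta run, not used for g, then gives 23.4% against readings of 25% and 24%.

The last addition is time. Substrate in the beta run falls more slowly later, at about 0.0292 /min between 30.0 min and 60.0 min, and at 60.0 min the beta, alpha and eta runs still read 5%, 3% and 4% substrate, a remainder that the line for Y leaves aside. The eta product moves from 78% to 77% between 30.0 min and 60.0 min, a change smaller than the scatter. Y rises with a, so this reckoning ranks the flasks by charge at both times, with alder at 76.4% and cedar at 22.8%.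

The forecast, resting on “a first-order loss competing with dimerisation”, gives alder > ash > elm > larch > maple > cedar at 1.0 h and alder > ash > elm > larch > maple > cedar at 4.0 h. Its top of 77% is higher and its low of 23.5% higher than this reckoning's values, with a/S0 near 27 per molar.

The flasks give alder > ash > elm > larch > maple > cedar at 1.0 h and alder > ash > elm > larch > maple > cedar at 4.0 h, with top 77.2% and low 23.6%.

    2 substrate → product (k = 0.0120 /M/s)
    substrate ⇌ dormant form (K = 26.4, k = 9.20 × 10⁻⁴ /s)
    crystals ⇌ product, rate k3*(cs3 - [product]) while solid is left; crystals form when [product] > cs3 (solubility = 1.10 mM, k = 0.00574 /s)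

The loss is the dormant form: alder holds 21.8% of its charge there at 1.00 h, beside 77.2% product, crystals counted in. Alder's competition number, 10.3, stands beside the simulated start ratio of 10, the forward use of substrate by pairing over that by the path to dormant form. The neighbour flask, alder's recipe with 0.24 M of substrate, has a = 6.17, so the same line gives 68.1%. That flask gives 69.0% product at 1.00 h, with 29.6% as dormant form and 1.40% as substrate.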